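## Retrosynthetic overview

1. Target 14 ⇐ O-debenzylation, ester reduction, methylene acetal cleavage and alkene saturation ⇐ trans-4-aryl-5-aryloxy-1,3-dioxane 9.
2. Feature used: the 1,3-diol C7(OH)–C8–C9H2OH on ring A, with the ring B aryloxy group on C8, is the opened form of a 4-aryl-1,3-dioxane, the Prins adduct of a C7=C8 styrene and formaldehyde.
3. Key disconnection: dioxane 9 ⇒ (E)-enol ether 7 + two CH2O (bonds C8–C9 and C7–O, the O–CH2–O bridge, both stereocentres).
4. Enol ether 7 ⇒ (E)-β-bromostyrene 5 + methyl ferulate 6 (vinylic C–O coupling); 5 ⇒ aldehyde 1 + malonic acid 2.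
5. Ring order: rings A and B are bought; the only ring made is the 1,3-dioxane (step 4), opened again in step 6.

Key step: step 4

Assumption 1: the sense of induction of the chiral acid on an aryl enol ether cannot be predicted, so the catalyst antipode that delivers (4S,5R)-9 is chosen in a first small run; both antipodes are equally accessible.

Assumption 2: intermediate 11 is drawn with silicon on O9 and the pyridinium unit on the O7 side; the other regioisomer would hydrolyse to the same diol 12.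

## Route

Step 1
Reactants: 1 3,4-bis(benzyloxy)benzaldehyde; 2 malonic acid
Product: 4 (E)-3-[3,4-bis(benzyloxy)phenyl]prop-2-enoic acid, via arylidenemalonic acid 3 (not isolated)
Conditions: pyridine, piperidine (cat.), 90 °C then reflux
Reagents that add atoms: none
Why: Knoevenagel–Doebner condensation, in which the arylidenemalonic acid loses CO2 in hot pyridine to give the thermodynamically favoured (E)-cinnamic acid.

Step 2
Reactants: 4 (E)-3-[3,4-bis(benzyloxy)phenyl]prop-2-enoic acid
Product: 5 (E)-1,2-bis(benzyloxy)-4-(2-bromoethenyl)benzene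
Conditions: NBS (1.05 equiv), LiOAc (10 mol %), MeCN/H2O, rt, dark
Reagents that add atoms: N-bromosuccinimide, O=C1CCC(=O)N1Br
Why: catalytic Hunsdiecker bromodecarboxylation, which works best on electron-rich cinnamic acids because the bromonium/benzylic cation is stabilised by the para oxygen, and anti loss of CO2 should give the (E)-bromide.

Step 3
Reactants: 5 (E)-1,2-bis(benzyloxy)-4-(2-bromoethenyl)benzene; 6 methyl ferulate
Product: 7 methyl (E)-3-[4-[(E)-2-[3,4-bis(benzyloxy)phenyl]ethenyloxy]-3-methoxyphenyl]prop-2-enoate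
Conditions: CuI (10 mol %), N,N-dimethylglycine·HCl (30 mol %), Cs2CO3 (2 equiv), 1,4-dioxane, 90 °C, Ar
Reagents that add atoms: none
Why: Ullmann-type C–O coupling of a vinyl bromide with a phenoxide under CuI/amino acid catalysis, which proceeds at the sp2 carbon with retention of the (E) geometry.

Step 4
Reactants: 7 methyl (E)-3-[4-[(E)-2-[3,4-bis(benzyloxy)phenyl]ethenyloxy]-3-methoxyphenyl]prop-2-enoate; 8 paraformaldehyde (as formaldehyde, first CH2O unit)
Product: 9 methyl (E)-3-[4-[[(4S,5R)-4-[3,4-bis(benzyloxy)phenyl]-1,3-dioxan-5-yl]oxy]-3-methoxyphenyl]prop-2-enoate (trans-4,5)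
Conditions: (CH2O)n (4 equiv of CH2O), chiral IDPi Brønsted acid (BINOL-derived imidodiphosphorimidate, N-triflyl core, bulky 3,3'-aryl groups; 5 mol %), CHCl3/cyclohexane, −20 °C
Reagents that add atoms: formaldehyde (second CH2O unit, from the same paraformaldehyde 8), C=O
Why: Proposed new method: the confined chiral acid protonates formaldehyde and the ion pair is attacked by C8 of the enol ether, which forms C8–C9 and leaves positive charge at C7 as a para-quinoid oxocarbenium ion of the 3,4-bis(benzyloxy)phenyl ring; the C9 oxygen takes up a second formaldehyde and the hemiacetal oxygen closes on C7. The closest known reactions are the imidodiphosphorimidate-catalysed enantioselective Prins reaction of styrenes with paraformaldehyde to 4-aryl-1,3-dioxanes and the trans-selective acid-catalysed Prins reaction of anethole, but a β-aryloxystyrene has not been used as the alkene. The single new ring, the 1,3-dioxane, closes by attack of the hemiacetal oxygen on the benzylic cation C7 (six-membered, chair-like; in the concerted asynchronous limit a suprafacial addition across C7=C8). C8 is set in the C–C bond-forming event by the alkene face left open in the chiral anion pocket, and C7 is set relative to C8 because syn addition to the (E)-alkene, or diequatorial chair closure if a free cation intervenes, both lead to the trans (4S,5R) ring. The step needs C8 and not C7 as the nucleophilic carbon, trans closure and one enantiomer: the dialkoxyphenyl ring is the stronger donor and the aryloxy oxygen is weakened by conjugation with ring B and its para acrylate, which should direct the electrophile to C8, while the acrylate also makes ring B too electron-poor to capture the cation.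

Step 5
Reactants: 9 methyl (E)-3-[4-[[(4S,5R)-4-[3,4-bis(benzyloxy)phenyl]-1,3-dioxan-5-yl]oxy]-3-methoxyphenyl]prop-2-enoate
Product: 10 methyl 3-[4-[[(4S,5R)-4-[3,4-bis(benzyloxy)phenyl]-1,3-dioxan-5-yl]oxy]-3-methoxyphenyl]propanoate
Conditions: H2 (1–3 atm), RhCl(PPh3)3 (5 mol %), toluene/EtOH (1:1), 40 °C
Reagents that add atoms: none
Why: homogeneous hydrogenation with RhCl(PPh3)3 saturates the unhindered conjugated alkene and leaves the benzyl ethers and the benzylic acetal C–O bond untouched.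

Step 6
Reactants: 10 methyl 3-[4-[[(4S,5R)-4-[3,4-bis(benzyloxy)phenyl]-1,3-dioxan-5-yl]oxy]-3-methoxyphenyl]propanoate
Product: 12 methyl 3-[4-[[(1S,2R)-1-[3,4-bis(benzyloxy)phenyl]-1,3-dihydroxypropan-2-yl]oxy]-3-methoxyphenyl]propanoate, via pyridinium triflate 11 (not isolated)
Conditions: TMSOTf (3 equiv), 2,2'-bipyridyl (4 equiv), CH2Cl2, 0 °C to rt; then H2O, rt
Reagents that add atoms: none
Why: known mild methylene acetal cleavage, in which O-silylation opens the acetal to an oxocarbenium ion that bipyridyl traps as the N-(alkoxymethyl)pyridinium salt 11 and water then hydrolyses the N,O-acetal and the silyl ether; no bond to C7 or C8 is broken, so both stereocentres are kept.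

Step 7
Reactants: 12 methyl 3-[4-[[(1S,2R)-1-[3,4-bis(benzyloxy)phenyl]-1,3-dihydroxypropan-2-yl]oxy]-3-methoxyphenyl]propanoate
Product: 13 (1S,2R)-1-[3,4-bis(benzyloxy)phenyl]-2-[4-(3-hydroxypropyl)-2-methoxyphenoxy]propane-1,3-diol
Conditions: LiAlH4 (3 equiv), THF, 0 °C to rt; aq. potassium sodium tartrate (KNaC4H4O6) work-up
Reagents that add atoms: none
Why: hydride reduction of the methyl ester to the primary alcohol; the diol is carried as inert alkoxides and the benzyl and aryl ethers are stable to LiAlH4.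

Step 8
Reactants: 13 (1S,2R)-1-[3,4-bis(benzyloxy)phenyl]-2-[4-(3-hydroxypropyl)-2-methoxyphenoxy]propane-1,3-diol
Product: 14 (1S,2R)-1-(3,4-dihydroxyphenyl)-2-[4-(3-hydroxypropyl)-2-methoxyphenoxy]propane-1,3-diol (erythro, 7S,8R; CNP0319307.1)
Conditions: H2 (1 atm), 10% Pd/C, EtOAc/MeOH, rt, stopped after two equivalents of H2
Reagents that add atoms: none
Why: catalytic hydrogenolysis of the two aryl benzyl ethers under neutral conditions, which should be much faster than cleavage of the secondary benzylic C7–OH.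

## Compound list

1 | 3,4-bis(benzyloxy)benzaldehyde | O=Cc1ccc(OCc2ccccc2)c(OCc2ccccc2)c1 | starting material
2 | malonic acid | OC(=O)CC(=O)O | starting material
3 | 2-[3,4-bis(benzyloxy)benzylidene]malonic acid | OC(=O)C(=Cc1ccc(OCc2ccccc2)c(OCc2ccccc2)c1)C(=O)O | intermediate (not isolated)
4 | (E)-3-[3,4-bis(benzyloxy)phenyl]prop-2-enoic acid | OC(=O)/C=C/c1ccc(OCc2ccccc2)c(OCc2ccccc2)c1 | intermediate
5 | (E)-1,2-bis(benzyloxy)-4-(2-bromoethenyl)benzene | Br/C=C/c1ccc(OCc2ccccc2)c(OCc2ccccc2)c1 | intermediate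
6 | methyl ferulate | COC(=O)/C=C/c1ccc(O)c(OC)c1 | starting material
7 | methyl (E)-3-[4-[(E)-2-[3,4-bis(benzyloxy)phenyl]ethenyloxy]-3-methoxyphenyl]prop-2-enoate | COC(=O)/C=C/c1ccc(O/C=C/c2ccc(OCc3ccccc3)c(OCc3ccccc3)c2)c(OC)c1 | intermediate
8 | paraformaldehyde (as formaldehyde) | C=O | starting material
9 | methyl (E)-3-[4-[[(4S,5R)-4-[3,4-bis(benzyloxy)phenyl]-1,3-dioxan-5-yl]oxy]-3-methoxyphenyl]prop-2-enoate | COC(=O)/C=C/c1ccc(O[C@H](CO3)[C@@H](OC3)c2ccc(OCc4ccccc4)c(OCc4ccccc4)c2)c(OC)c1 | intermediate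
10 | methyl 3-[4-[[(4S,5R)-4-[3,4-bis(benzyloxy)phenyl]-1,3-dioxan-5-yl]oxy]-3-methoxyphenyl]propanoate | COC(=O)CCc1ccc(O[C@H](CO3)[C@@H](OC3)c2ccc(OCc4ccccc4)c(OCc4ccccc4)c2)c(OC)c1 | intermediate
11 | 1-[[(1S,2R)-1-[3,4-bis(benzyloxy)phenyl]-2-[2-methoxy-4-(3-methoxy-3-oxopropyl)phenoxy]-3-(trimethylsilyloxy)propoxy]methyl]-2-(pyridin-2-yl)pyridinium triflate | COC(=O)CCc1ccc(O[C@H](CO[Si](C)(C)C)[C@@H](OC[n+]3ccccc3-c3ccccn3)c2ccc(OCc4ccccc4)c(OCc4ccccc4)c2)c(OC)c1.[O-]S(=O)(=O)C(F)(F)F | intermediate (not isolated)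
12 | methyl 3-[4-[[(1S,2R)-1-[3,4-bis(benzyloxy)phenyl]-1,3-dihydroxypropan-2-yl]oxy]-3-methoxyphenyl]propanoate | COC(=O)CCc1ccc(O[C@H](CO)[C@@H](O)c2ccc(OCc3ccccc3)c(OCc3ccccc3)c2)c(OC)c1 | intermediate
13 | (1S,2R)-1-[3,4-bis(benzyloxy)phenyl]-2-[4-(3-hydroxypropyl)-2-methoxyphenoxy]propane-1,3-diol | COc1cc(CCCO)ccc1O[C@H](CO)[C@@H](O)c1ccc(OCc2ccccc2)c(OCc2ccccc2)c1 | intermediate
14 | (1S,2R)-1-(3,4-dihydroxyphenyl)-2-[4-(3-hydroxypropyl)-2-methoxyphenoxy]propane-1,3-diol | COc1cc(CCCO)ccc1O[C@H](CO)[C@@H](O)c1ccc(O)c(O)c1 | target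

## Step count and risks

Total step count: 8. Longest linear sequence: 8 steps (from aldehyde 1).

Steps most likely to fail:

1. Step 4 (the proposed new method). The formaldehyde electrophile may add to C7 instead of C8 (enol-ether regiochemistry), the acid may hydrolyse or oligomerise the enol ether, or facial control may be poor on this new alkene class. The fallback uses known chemistry only, sets out from methyl ferulate 6 and aldehyde 1, and comes back at triol 13. Hydrogenation of 6 (H2, Pd/C, EtOAc) would give methyl 3-(4-hydroxy-3-methoxyphenyl)propanoate F1. O-Alkylation (K2CO3, acetone) with (S)-4-benzyl-3-(bromoacetyl)oxazolidin-2-one F2, itself prepared by N-acylation of (S)-4-benzyloxazolidin-2-one with bromoacetyl bromide (n-BuLi, THF, −78 °C), would give the aryloxyacetyl imide F3. An Evans syn-aldol reaction of its dibutylboron enolate (Bu2BOTf, i-Pr2NEt, CH2Cl2, −78 °C) with 1 should give the (7R,8S) threo aldol adduct F4. LiBH4 (excess, THF/MeOH) would remove the auxiliary and reduce the methyl ester, giving the threo triol F5. TBSCl/imidazole would silylate the two primary alcohols to the bis-silyl ether F6. Mitsunobu inversion at C7 (4-nitrobenzoic acid, PPh3, DIAD, THF) would give the erythro 4-nitrobenzoate F7, K2CO3/MeOH the erythro alcohol F8, and Bu4NF in THF then 13.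

2. Step 6. The electron-rich benzylic C7–O bond may ionise in competition with activation at the acetal carbon, which would epimerise C7 or cause elimination. The fallback deactivates ring A before a classical acetolysis; it sets out from 10 and comes back at target 14. Hydrogenolysis (H2, Pd/C) would give the catechol dioxane F9, and Ac2O/pyridine the catechol diacetate F10, whose ring A no longer supports a C7 cation. Acetolysis (Ac2O, cat. H2SO4, 0 °C) would open the methylene acetal to the acetate/acetoxymethyl ether F11 (drawn as the 9-O-acetyl, 7-O-acetoxymethyl isomer; the other isomer converges). LiAlH4 (THF, 0 °C, mild acidic work-up) would then cleave all acetates and reduce the methyl ester to give 14.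

3. Step 3. Oxidative addition of the electron-rich vinyl bromide may be slow, and the alkene geometry or the product enol ether may not survive hot basic conditions. The fallback reverses the polarity of the coupling; it sets out from bromide 5 and comes back at enol ether 7. Bromine–lithium exchange (t-BuLi, THF, −78 °C), B(OiPr)3 and aqueous acid would give (E)-2-[3,4-bis(benzyloxy)phenyl]ethenylboronic acid F12. Oxidative Chan–Lam coupling with phenol 6 (Cu(OAc)2, pyridine, 4 Å sieves, CH2Cl2, air, rt) should then give 7 with retention of geometry.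

## Further compounds

F1 | step 4 | methyl 3-(4-hydroxy-3-methoxyphenyl)propanoate | COC(=O)CCc1ccc(O)c(OC)c1
F2 | step 4 | (S)-4-benzyl-3-(bromoacetyl)oxazolidin-2-one | BrCC(=O)N1[C@@H](Cc2ccccc2)COC1=O
F3 | step 4 | methyl 3-[4-[2-[(S)-4-benzyl-2-oxooxazolidin-3-yl]-2-oxoethoxy]-3-methoxyphenyl]propanoate | COC(=O)CCc1ccc(OCC(=O)N2[C@@H](Cc3ccccc3)COC2=O)c(OC)c1
F4 | step 4 | methyl 3-[4-[[(2S,3R)-1-[(S)-4-benzyl-2-oxooxazolidin-3-yl]-3-[3,4-bis(benzyloxy)phenyl]-3-hydroxy-1-oxopropan-2-yl]oxy]-3-methoxyphenyl]propanoate | COC(=O)CCc1ccc(O[C@H](C(=O)N2[C@@H](Cc3ccccc3)COC2=O)[C@H](O)c2ccc(OCc3ccccc3)c(OCc3ccccc3)c2)c(OC)c1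
F5 | step 4 | (1R,2R)-1-[3,4-bis(benzyloxy)phenyl]-2-[4-(3-hydroxypropyl)-2-methoxyphenoxy]propane-1,3-diol | COc1cc(CCCO)ccc1O[C@H](CO)[C@H](O)c1ccc(OCc2ccccc2)c(OCc2ccccc2)c1
F6 | step 4 | (1R,2R)-1-[3,4-bis(benzyloxy)phenyl]-3-(tert-butyldimethylsilyloxy)-2-[4-[3-(tert-butyldimethylsilyloxy)propyl]-2-methoxyphenoxy]propan-1-ol | COc1cc(CCCO[Si](C)(C)C(C)(C)C)ccc1O[C@H](CO[Si](C)(C)C(C)(C)C)[C@H](O)c1ccc(OCc2ccccc2)c(OCc2ccccc2)c1
F7 | step 4 | (1S,2R)-1-[3,4-bis(benzyloxy)phenyl]-3-(tert-butyldimethylsilyloxy)-2-[4-[3-(tert-butyldimethylsilyloxy)propyl]-2-methoxyphenoxy]propyl 4-nitrobenzoate | COc1cc(CCCO[Si](C)(C)C(C)(C)C)ccc1O[C@H](CO[Si](C)(C)C(C)(C)C)[C@@H](OC(=O)c1ccc(cc1)[N+](=O)[O-])c1ccc(OCc2ccccc2)c(OCc2ccccc2)c1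
F8 | step 4 | (1S,2R)-1-[3,4-bis(benzyloxy)phenyl]-3-(tert-butyldimethylsilyloxy)-2-[4-[3-(tert-butyldimethylsilyloxy)propyl]-2-methoxyphenoxy]propan-1-ol | COc1cc(CCCO[Si](C)(C)C(C)(C)C)ccc1O[C@H](CO[Si](C)(C)C(C)(C)C)[C@@H](O)c1ccc(OCc2ccccc2)c(OCc2ccccc2)c1
F9 | step 6 | methyl 3-[4-[[(4S,5R)-4-(3,4-dihydroxyphenyl)-1,3-dioxan-5-yl]oxy]-3-methoxyphenyl]propanoate | COC(=O)CCc1ccc(O[C@H](CO3)[C@@H](OC3)c2ccc(O)c(O)c2)c(OC)c1
F10 | step 6 | methyl 3-[4-[[(4S,5R)-4-(3,4-diacetoxyphenyl)-1,3-dioxan-5-yl]oxy]-3-methoxyphenyl]propanoate | COC(=O)CCc1ccc(O[C@H](CO3)[C@@H](OC3)c2ccc(OC(C)=O)c(OC(C)=O)c2)c(OC)c1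
F11 | step 6 | methyl 3-[4-[[(1S,2R)-3-acetoxy-1-(acetoxymethoxy)-1-(3,4-diacetoxyphenyl)propan-2-yl]oxy]-3-methoxyphenyl]propanoate | COC(=O)CCc1ccc(O[C@H](COC(C)=O)[C@@H](OCOC(C)=O)c2ccc(OC(C)=O)c(OC(C)=O)c2)c(OC)c1
F12 | step 3 | (E)-2-[3,4-bis(benzyloxy)phenyl]ethenylboronic acid | OB(O)/C=C/c1ccc(OCc2ccccc2)c(OCc2ccccc2)c1
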